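## Structural features

Compound 17 is a single oxolane ring, labelled here O1–C2–C3–C4–C5 (systematic names keep their own locants). It carries a 3,4,5-trimethoxyphenyl group on C2, a hydroxymethyl group on C3 and a 3,4,5-trimethoxybenzoyl group on C4; C5 is an unsubstituted methylene. C2 (S), C3 (S) and C4 (R) are contiguous stereocentres: aryl and hydroxymethyl are cis, hydroxymethyl and aroyl are trans. The C2–O1 bond is a benzylic ether next to an electron-rich ring and ionises under acid. C4 is α to the ketone and epimerisable, O1 sits β to that ketone through C5, and a C4 epimer would be trapped by the γ-hydroxyl as a cis-fused bicyclic lactol. The real difficulty is the contra-thermodynamic 2,3-cis relationship beside a labile benzylic centre, in one enantiomeric series; C4 can be left to thermodynamics. The key step uses the fact that O1 bridges C2 and C5 across C3 and C4, with a carbonyl carbon on C4. This is the pattern left when the oxygen of a 2-aryl-3-vinyl oxirane, whose vinyl group is an acrylate, moves from C3 to the acrylate terminus C5. The resulting C3=C4 alkene already holds both carbon substituents and is conjugated to the ester, so C3 and C4 can afterwards be set from C2 alone.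

## Logic of the disconnections

17 ⇒ 16. The O–Si bond of the primary alcohol is cut last. The hydroxyl must be masked through the organomagnesium steps and kept away from the ester and ketone. The unmasking must be neither basic enough to epimerise C4 nor acidic enough to ionise C2–O1.

16 ⇒ 13 + 14 (through 15). The bond between the ketone carbon and its aryl ring is cut. This removes half of the aromatic mass, returns the C4 substituent to the carboxylic oxidation level and draws the second ring from a simple aryl bromide. The forward step must stop at single addition, which the N-methoxy-N-methylamide of 13 secures.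

13 ⇒ 12. The amide C–N bond is cut back to a methyl ester. The ester is the group that the key step needs as acceptor, so no functional group is carried only for the endgame. Aminolysis must not disturb C4, which by then is in its preferred configuration.

12 ⇒ 10 (through 11). The C3–H and C4–H bonds are removed, giving a tetrasubstituted C3=C4 enoate. Two stereocentres are traded for one alkene, and C2 becomes the only control element. Hydride must reach C3 from the face opposite the aryl group (2,3-cis), and C4 is then equilibrated to trans. A plain [(Ph3P)CuH]6 reduction is unlikely to attack so hindered a β-carbon, so a ligand-accelerated copper hydride is planned.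

10 ⇒ 8 (through 9). O1–C5 is cut and O1 is reattached to C3, contracting the dihydrofuran to a vinyl oxirane. The forward reaction is a strain-releasing isomerisation that builds the ring without touching C2. The simplification is large: the heterocycle becomes the epoxide of a dienyl alcohol. The forward step must break the tertiary allylic C3–O bond and not the benzylic C2–O bond. Iodide catalysis is therefore chosen over Cu(hfacac)2, because a Lewis acid would favour ionisation next to the trimethoxyphenyl ring.

8 ⇒ 7 ⇒ 6. The O–Si bond and then both oxirane C–O bonds are cut, leaving an allylic alcohol. The free hydroxyl directs a titanium tartrate epoxidation, which fixes the absolute configuration of C2. The forward step must select the styrenyl alkene over the acrylate and needs D-(−)-tartrate for the required enantiomer.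

6 ⇒ 3 + 5. The sp2–sp2 bond between C3 and C4 is cut. Both partners are geometrically defined and small. The coupling must retain the alkene geometry (aryl trans to the hydroxymethyl group) and avoid cine substitution at the 1-substituted vinylstannane.

5 ⇒ 4. The C–Sn and C–H bonds are removed to give the alkynoate; the hydrostannation must place tin on the α-carbon.

3 ⇒ 2 ⇒ 1. The carbinol C–H and then the C–I bond are removed. Iodination at the α-carbon of the enal keeps aryl trans to the carbonyl group, and the reduction must be strictly 1,2.

## Other disconnections considered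

Alternative 1: The cut is C4–C5. In the forward sense the (Z)-trimethylsilyl enol ether A1 of the open-chain aryl ketone carries a methoxymethyl ether on the C2 oxygen and a pivalate on the C3 hydroxymethyl group. TMSOTf would ionise the acetal to an O1=C5H2 oxocarbenium ion, which the enol ether attacks through C4 to give the pivalate A2 of the target.
- In its favour: both aryl rings and the ketone are in place at ring closure, so A2 is one acyl cleavage from 17 and no late organometallic addition is needed. This endgame is better than the chosen one, and the route is tin-free, which is also better. C4 again rests on thermodynamics, which is equal.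
- Against it here: the closure is 5-endo with respect to the C5=O1 bond, a less favourable geometry than the 5-exo displacement of the chosen plan. TMSOTf is a strong Lewis acid beside a benzylic C2–O bond activated by the trimethoxyphenyl ring, so ionisation at C2 competes with ionisation of the acetal. The pivalate carbonyl can intercept either cation. Removing a pivalate next to a γ-hydroxy ketone needs alkoxide or hydride, which threatens C4 or the ketone.
- Comparison: structurally, A1 needs C2 and C3 set beforehand by an auxiliary-controlled aldol, against one catalytic epoxidation plus substrate control. Mechanistically it is cationic at the very centre that must not ionise, whereas the chosen step is anionic and leaves C2–O intact. In step count the two are about equal: a shorter end, a longer front.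

Alternative 2: The cut is C2–C3. The α-diazo ester A3 has a 3,4,5-trimethoxybenzyl ether at the C5 oxygen and a dioxolane-masked aryl ketone on C4. Rh2(PTTL)4 (the matched enantiomer, whichever gives the drawn configuration) would convert it into a carbene at C3 that inserts into the benzylic C–H bond in a 1,5 sense to give the oxolane ester A4.
- In its favour: one catalytic step forms a C–C bond, the ring and two stereocentres (C2 and C3). This is better than the chosen key step, which creates none. The 2,3-cis outcome typical of such insertions next to oxygen is the relationship the target needs. The C–H bond is activated by oxygen and by the electron-rich ring.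
- Against it here: the carbene carbon has a hydrogen on C4, so 1,2-hydride migration is the classical competing path for alkyl-substituted diazo esters. C4 must be made enantiopure beforehand and matched with the chiral catalyst to give 3,4-trans. Diazo transfer onto a β-branched ester needs an activating acyl group. The electron-rich arenes invite cyclopropanation. The C3 ester of A4 sits cis to the aryl group and is epimerisable until reduced. LiAlH4 reduction and an acidic ketal hydrolysis beside the benzylic ether remain.
- Comparison: stereochemical economy is better on paper. Mechanistic risk is clearly higher than for an isomerisation that only moves an oxygen. Step count is equal at best, because A3 is long to prepare.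

Alternative 3: The cuts are O1–C2 and C4–C5. The trans cyclopropane diester A5 would be activated by Sn(OTf)2 and attacked at the benzylic carbon by the oxygen of formaldehyde A6 with inversion; the malonate then closes on the carbonyl carbon to give the geminal diester A7.
- In its favour: two ring bonds form in one convergent step, which is better than one bond in the chosen step. Stereospecific inversion turns the trans cyclopropane into the 2,3-cis oxolane, so C2 and C3 both come from one asymmetric cyclopropanation and no facial reduction is needed. After dealkoxycarbonylation the thermodynamic C4 logic and the amide/Grignard endgame are the same, which is equal.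
- Against it here: a donor as strong as trimethoxyphenyl lets the Lewis acid open the cyclopropane to a benzylic cation–malonate zwitterion before A6 arrives, which erodes the stereospecificity on which C2 and the cis relationship depend. Monomeric A6 is an awkward, oligomerising partner. 2,3-Disubstituted cyclopropane diesters react slowly. A high-temperature Krapcho dealkoxycarbonylation is added.
- Comparison: absolute stereochemistry from one catalytic step is equal. The mechanism depends on SN2-like behaviour at C2, the centre whose bond the chosen plan never breaks. Step count is comparable, since cyclopropane synthesis and decarboxylation consume the gain of the two-bond annulation.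

Key step: step 7

Remark on the chemistry: C2 has the same spatial arrangement from 7 to 17. Its descriptor is R up to 10 and S from 11 on only because the neighbouring ring carbon outranks the aryl group until it becomes a saturated CH. The 3,4-trans ester is assumed to be the more stable C4 epimer while the C2 and C3 substituents are cis.

## Route

Step 1
Reactants: 1 (E)-3-(3,4,5-trimethoxyphenyl)prop-2-enal
Product: 2 (Z)-2-iodo-3-(3,4,5-trimethoxyphenyl)prop-2-enal
Conditions: I2, K2CO3, DMAP (20 mol%), THF–H2O, rt
Reagents that add atoms: iodine, II
Why: Amine-catalysed α-iodination of an enal (conjugate addition of DMAP, iodination of the enolate, E1cB loss of DMAP); the elimination restores the more stable alkene with aryl trans to the formyl group, which is the (Z)-iodide.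

Step 2
Reactants: 2 (Z)-2-iodo-3-(3,4,5-trimethoxyphenyl)prop-2-enal
Product: 3 (Z)-2-iodo-3-(3,4,5-trimethoxyphenyl)prop-2-en-1-ol
Conditions: NaBH4, CeCl3·7H2O, MeOH, 0 °C
Reagents that add atoms: none
Why: Luche reduction; the cerium-modified borohydride reduces the aldehyde in 1,2 fashion and leaves the vinyl iodide and the alkene geometry untouched.

Step 3
Reactants: 4 methyl prop-2-ynoate (methyl propiolate)
Product: 5 methyl 2-(tributylstannyl)prop-2-enoate
Conditions: Bu3SnH, Pd(PPh3)4 (2 mol%), THF, 0 °C to rt
Reagents that add atoms: tributyltin hydride, CCCC[SnH](CCCC)CCCC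
Why: Syn-hydrostannation of an alkynoate under zerovalent palladium catalysis places tin on the α-carbon, the usual regiochemistry for propiolates; the minor β-stannyl isomer would be removed by chromatography.

Step 4
Reactants: 3 (Z)-2-iodo-3-(3,4,5-trimethoxyphenyl)prop-2-en-1-ol; 5 methyl 2-(tributylstannyl)prop-2-enoate
Product: 6 methyl (3E)-3-(hydroxymethyl)-2-methylidene-4-(3,4,5-trimethoxyphenyl)but-3-enoate
Conditions: Pd2(dba)3 (2.5 mol%), AsPh3, CuI (10 mol%), DMF, rt to 40 °C
Reagents that add atoms: none
Why: Stille coupling with retention of the iodide geometry; CuI and the weakly bound arsine speed transmetalation of the hindered 1-substituted vinylstannane and suppress cine substitution, and the neutral medium spares the hydroxy ester. The aryl group cis to the new acrylate unit disfavours the s-cis diene conformer, so cycloaddition dimerisation should be slow.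

Step 5
Reactants: 6 methyl (3E)-3-(hydroxymethyl)-2-methylidene-4-(3,4,5-trimethoxyphenyl)but-3-enoate
Product: 7 methyl 2-[(2R,3R)-2-(hydroxymethyl)-3-(3,4,5-trimethoxyphenyl)oxiran-2-yl]prop-2-enoate
Conditions: Ti(OiPr)4 (10 mol%), D-(−)-diisopropyl tartrate (12 mol%), t-BuOOH, 4 Å MS, CH2Cl2, −20 °C
Reagents that add atoms: tert-butyl hydroperoxide, CC(C)(C)OO
Why: Sharpless asymmetric epoxidation of a 2,3-disubstituted allylic alcohol; only the alkene of the allylic alcohol is epoxidised (the acrylate is electron-poor and homoallylic), and D-(−)-tartrate delivers oxygen to the face that gives (2R,3R)-3-arylglycidols from (E)-3-arylallyl alcohols, which sets C2 of the target. Syn addition keeps aryl trans to the hydroxymethyl group.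

Step 6
Reactants: 7 methyl 2-[(2R,3R)-2-(hydroxymethyl)-3-(3,4,5-trimethoxyphenyl)oxiran-2-yl]prop-2-enoate
Product: 8 methyl 2-[(2R,3R)-2-{[tert-butyl(dimethyl)silyl]oxymethyl}-3-(3,4,5-trimethoxyphenyl)oxiran-2-yl]prop-2-enoate
Conditions: TBSCl, imidazole, DMF, 0 °C to rt
Reagents that add atoms: tert-butyldimethylsilyl chloride, CC(C)(C)[Si](C)(C)Cl
Why: Standard silylation of a primary alcohol under weakly basic conditions that trigger neither Payne rearrangement nor epoxide opening.

Step 7
Reactants: 8 methyl 2-[(2R,3R)-2-{[tert-butyl(dimethyl)silyl]oxymethyl}-3-(3,4,5-trimethoxyphenyl)oxiran-2-yl]prop-2-enoate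
Product: 10 methyl (5R)-4-{[tert-butyl(dimethyl)silyl]oxymethyl}-5-(3,4,5-trimethoxyphenyl)-2,5-dihydrofuran-3-carboxylate, via allylic iodide alkoxide 9 (not isolated)
Conditions: LiI (20 mol%), THF, 50 °C
Reagents that add atoms: none
Why: Iodide adds in SN2′ (conjugate) fashion to the methylene terminus of the acrylate while lithium assists departure of the oxirane oxygen from the tertiary allylic carbon C3, giving alkoxide 9 with the iodomethyl group and the carbinol cis on the new C3=C4 alkene. The alkoxide, still bonded to C2, then displaces iodide at C5 and returns the catalyst; this closure is 5-exo-tet. The closest known reaction type is the iodide-catalysed isomerisation of vinyl oxiranes to 2,5-dihydrofurans, of which the Cu(hfacac)2-catalysed version is the Lewis acid counterpart. No stereocentre is created: C2 keeps its configuration because its C–O bond is never broken, and the quaternary oxirane carbon becomes sp2. The selectivity needed is cleavage of C3–O and not of the benzylic C2–O bond; the acrylate makes C5 a soft, unhindered acceptor for iodide, C2 is flanked by a quaternary carbon, and the absence of a strong Lewis acid avoids ionisation next to the electron-rich ring. The cis relationship of aryl and acrylate on the oxirane should turn the small methylene arm, not the ester, toward C2 in the reactive rotamer, which is the alkene geometry that ring closure needs. An alkoxide formed through the other rotamer can revert to 8 by the reverse conjugate displacement.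

Step 8
Reactants: 10 methyl (5R)-4-{[tert-butyl(dimethyl)silyl]oxymethyl}-5-(3,4,5-trimethoxyphenyl)-2,5-dihydrofuran-3-carboxylate
Product: 12 methyl (3R,4S,5S)-4-{[tert-butyl(dimethyl)silyl]oxymethyl}-5-(3,4,5-trimethoxyphenyl)oxolane-3-carboxylate, via all-cis ester 11 (not isolated)
Conditions: Cu(OAc)2·H2O (5 mol%), 1,2-bis(diphenylphosphino)benzene (5 mol%), MeSiH(OMe)2, t-BuOH, toluene, rt; then NaOMe (0.3 equiv), MeOH, rt
Reagents that add atoms: none
Why: Ligand-accelerated copper hydride conjugate reduction, a more reactive relative of [(Ph3P)CuH]6: hydride is delivered to C3 from the face opposite the C2 aryl group, which fixes the 2,3-cis relationship, and protonation at C4 should give mainly the all-cis ester 11. Methoxide then equilibrates the only acidic centre, C4, to the 3,4-trans ester 12, in which the ester no longer eclipses the C3 substituent.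

Step 9
Reactants: 12 methyl (3R,4S,5S)-4-{[tert-butyl(dimethyl)silyl]oxymethyl}-5-(3,4,5-trimethoxyphenyl)oxolane-3-carboxylate
Product: 13 (3R,4S,5S)-4-{[tert-butyl(dimethyl)silyl]oxymethyl}-N-methoxy-N-methyl-5-(3,4,5-trimethoxyphenyl)oxolane-3-carboxamide
Conditions: MeNH(OMe)·HCl, i-PrMgCl, THF, −20 to 0 °C
Reagents that add atoms: N,O-dimethylhydroxylamine hydrochloride, CNOC.Cl
Why: Weinreb amide formation by aminolysis of the ester with the chloromagnesium amide; C4 is already in its preferred configuration, so transient enolisation is harmless.

Step 10
Reactants: 13 (3R,4S,5S)-4-{[tert-butyl(dimethyl)silyl]oxymethyl}-N-methoxy-N-methyl-5-(3,4,5-trimethoxyphenyl)oxolane-3-carboxamide; 14 5-bromo-1,2,3-trimethoxybenzene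
Product: 16 [(3R,4S,5S)-4-{[tert-butyl(dimethyl)silyl]oxymethyl}-5-(3,4,5-trimethoxyphenyl)oxolan-3-yl](3,4,5-trimethoxyphenyl)methanone, via aryl Grignard reagent 15 (not isolated)
Conditions: Mg, I2 (cat.), THF, reflux; then 13, THF, 0 °C to rt; aq NH4Cl
Reagents that add atoms: none
Why: Grignard addition to a Weinreb amide stops at the chelated tetrahedral intermediate, which releases the ketone only on work-up, so single addition is secured; the silyl ether and the benzylic ether are inert to the arylmagnesium reagent.

Step 11
Reactants: 16 [(3R,4S,5S)-4-{[tert-butyl(dimethyl)silyl]oxymethyl}-5-(3,4,5-trimethoxyphenyl)oxolan-3-yl](3,4,5-trimethoxyphenyl)methanone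
Product: 17 [(3R,4S,5S)-4-(hydroxymethyl)-5-(3,4,5-trimethoxyphenyl)oxolan-3-yl](3,4,5-trimethoxyphenyl)methanone
Conditions: TBAF, AcOH (1:1), THF, 0 °C to rt
Reagents that add atoms: none
Why: Fluoride-mediated cleavage of the primary silyl ether, buffered with acetic acid so that the medium is neither basic enough to epimerise C4 or open the β-alkoxy ketone nor acidic enough to ionise the benzylic C2–O1 bond. The trans arrangement of hydroxymethyl and aroyl groups prevents lactol formation.

## Compound list

1 | (E)-3-(3,4,5-trimethoxyphenyl)prop-2-enal | COc1cc(/C=C/C=O)cc(OC)c1OC | starting material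
2 | (Z)-2-iodo-3-(3,4,5-trimethoxyphenyl)prop-2-enal | COc1cc(/C=C(\I)C=O)cc(OC)c1OC | intermediate
3 | (Z)-2-iodo-3-(3,4,5-trimethoxyphenyl)prop-2-en-1-ol | COc1cc(/C=C(\I)CO)cc(OC)c1OC | intermediate
4 | methyl prop-2-ynoate | C#CC(=O)OC | starting material
5 | methyl 2-(tributylstannyl)prop-2-enoate | CCCC[Sn](CCCC)(CCCC)C(=C)C(=O)OC | intermediate
6 | methyl (3E)-3-(hydroxymethyl)-2-methylidene-4-(3,4,5-trimethoxyphenyl)but-3-enoate | COC(=O)C(=C)/C(CO)=C\c1cc(OC)c(OC)c(OC)c1 | intermediate
7 | methyl 2-[(2R,3R)-2-(hydroxymethyl)-3-(3,4,5-trimethoxyphenyl)oxiran-2-yl]prop-2-enoate | COC(=O)C(=C)[C@]1(CO)O[C@@H]1c2cc(OC)c(OC)c(OC)c2 | intermediate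
8 | methyl 2-[(2R,3R)-2-{[tert-butyl(dimethyl)silyl]oxymethyl}-3-(3,4,5-trimethoxyphenyl)oxiran-2-yl]prop-2-enoate | COC(=O)C(=C)[C@]1(CO[Si](C)(C)C(C)(C)C)O[C@@H]1c2cc(OC)c(OC)c(OC)c2 | intermediate
9 | lithium (1R,2Z)-2-{[tert-butyl(dimethyl)silyl]oxymethyl}-3-(iodomethyl)-4-methoxy-4-oxo-1-(3,4,5-trimethoxyphenyl)but-2-en-1-olate | COC(=O)/C(CI)=C(\CO[Si](C)(C)C(C)(C)C)[C@H]([O-])c1cc(OC)c(OC)c(OC)c1.[Li+] | intermediate
10 | methyl (5R)-4-{[tert-butyl(dimethyl)silyl]oxymethyl}-5-(3,4,5-trimethoxyphenyl)-2,5-dihydrofuran-3-carboxylate | COC(=O)C1=C(CO[Si](C)(C)C(C)(C)C)[C@@H](c2cc(OC)c(OC)c(OC)c2)OC1 | intermediate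
11 | methyl (3S,4S,5S)-4-{[tert-butyl(dimethyl)silyl]oxymethyl}-5-(3,4,5-trimethoxyphenyl)oxolane-3-carboxylate (all-cis) | COC(=O)[C@@H]1CO[C@H](c2cc(OC)c(OC)c(OC)c2)[C@@H]1CO[Si](C)(C)C(C)(C)C | intermediate
12 | methyl (3R,4S,5S)-4-{[tert-butyl(dimethyl)silyl]oxymethyl}-5-(3,4,5-trimethoxyphenyl)oxolane-3-carboxylate | COC(=O)[C@H]1CO[C@H](c2cc(OC)c(OC)c(OC)c2)[C@@H]1CO[Si](C)(C)C(C)(C)C | intermediate
13 | (3R,4S,5S)-4-{[tert-butyl(dimethyl)silyl]oxymethyl}-N-methoxy-N-methyl-5-(3,4,5-trimethoxyphenyl)oxolane-3-carboxamide | CON(C)C(=O)[C@H]1CO[C@H](c2cc(OC)c(OC)c(OC)c2)[C@@H]1CO[Si](C)(C)C(C)(C)C | intermediate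
14 | 5-bromo-1,2,3-trimethoxybenzene | COc1cc(Br)cc(OC)c1OC | starting material
15 | (3,4,5-trimethoxyphenyl)magnesium bromide | COc1cc([Mg]Br)cc(OC)c1OC | intermediate
16 | [(3R,4S,5S)-4-{[tert-butyl(dimethyl)silyl]oxymethyl}-5-(3,4,5-trimethoxyphenyl)oxolan-3-yl](3,4,5-trimethoxyphenyl)methanone | COc1cc(C(=O)[C@H]2CO[C@H](c3cc(OC)c(OC)c(OC)c3)[C@@H]2CO[Si](C)(C)C(C)(C)C)cc(OC)c1OC | intermediate
17 | [(3R,4S,5S)-4-(hydroxymethyl)-5-(3,4,5-trimethoxyphenyl)oxolan-3-yl](3,4,5-trimethoxyphenyl)methanone (CNP0148560.1) | COc1cc(C(=O)[C@H]2CO[C@H](c3cc(OC)c(OC)c(OC)c3)[C@@H]2CO)cc(OC)c1OC | target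

## Step count and least certain steps

Total step count: 11. Longest linear sequence: 10 steps (steps 1, 2 and 4 to 11, from 1 to 17); step 3 is a one-step side branch.

Step 7 (key step). Most likely failure: ring opening through the rotamer that places the ester, not the iodomethyl group, cis to the carbinol, followed by lactonisation of the lithium alkoxide onto the ester. A lesser risk is iodide attack at the benzylic carbon, which would erode the configuration of C2. The fallback caps the oxygen with silicon so that it is never a free alkoxide while the ring is open. It sets out from 8: TMSI with hexamethyldisilazane in CH2Cl2 at −78 °C should open the oxirane in the same SN2′ sense to methyl (2Z,4R)-3-{[tert-butyl(dimethyl)silyl]oxymethyl}-2-(iodomethyl)-4-(3,4,5-trimethoxyphenyl)-4-[(trimethylsilyl)oxy]but-2-enoate F1, which cannot lactonise and can be freed from its geometric isomer. K2CO3 in MeOH at 0 °C then removes the trimethylsilyl group selectively and the liberated oxygen closes on the iodomethyl carbon; the route is rejoined at 10.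

Step 8. Most likely failure: no conversion, because the tetrasubstituted β-carbon is too shielded for copper hydride, or incomplete facial discrimination at C3. The fallback replaces hydride conjugate addition by syn-hydrogenation from the face opposite the aryl group. It sets out from 10 with H2 and [Ir(cod)(PCy3)(py)]PF6 in CH2Cl2, a catalyst that reduces tetrasubstituted alkenes without hydrogenolysis of benzylic ethers, and comes back at 11, which is then equilibrated with NaOMe to 12 as in the main route. No compound outside the list is made (F0).

Step 4. Most likely failure: slow transmetalation of the 1-substituted vinylstannane, leading to cine substitution or protodestannylation, and lactonisation or oligomerisation of the dienyl hydroxy ester on prolonged heating. The fallback reverses the polarity of the coupling. It sets out from 3: Miyaura borylation (bis(pinacolato)diboron, PdCl2(dppf), KOAc, dioxane) should give (2E)-2-(4,4,5,5-tetramethyl-1,3,2-dioxaborolan-2-yl)-3-(3,4,5-trimethoxyphenyl)prop-2-en-1-ol F2, and Suzuki–Miyaura coupling with commercial methyl 2-bromoacrylate (Pd(PPh3)4, K3PO4, THF–H2O) comes back at 6.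

Step 5. Most likely failure: titanium-mediated opening of the electron-rich benzylic oxirane or lactonisation of the titanium-bound alkoxide onto the ester, and a slow epoxidation with lowered enantioselectivity because the alkene is cross-conjugated with an acrylate. The fallback drops the hydroxyl-directed method. It sets out from 6, which is silylated (TBSCl, imidazole) to methyl (3E)-3-{[tert-butyl(dimethyl)silyl]oxymethyl}-2-methylidene-4-(3,4,5-trimethoxyphenyl)but-3-enoate F3. Shi epoxidation with the D-fructose-derived ketone and KHSO5 under carbonate buffer at 0 °C is expected, by analogy with trans-β-methylstyrene, to attack the same face of the electron-rich trisubstituted alkene and leave the acrylate alone. It comes back at 8.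

Further compounds
F1 | step 7 | methyl (2Z,4R)-3-{[tert-butyl(dimethyl)silyl]oxymethyl}-2-(iodomethyl)-4-(3,4,5-trimethoxyphenyl)-4-[(trimethylsilyl)oxy]but-2-enoate | COC(=O)/C(CI)=C(\CO[Si](C)(C)C(C)(C)C)[C@H](O[Si](C)(C)C)c1cc(OC)c(OC)c(OC)c1
F0 | step 8 | none | none
F2 | step 4 | (2E)-2-(4,4,5,5-tetramethyl-1,3,2-dioxaborolan-2-yl)-3-(3,4,5-trimethoxyphenyl)prop-2-en-1-ol | COc1cc(/C=C(\B2OC(C)(C)C(C)(C)O2)CO)cc(OC)c1OC
F3 | step 5 | methyl (3E)-3-{[tert-butyl(dimethyl)silyl]oxymethyl}-2-methylidene-4-(3,4,5-trimethoxyphenyl)but-3-enoate | COC(=O)C(=C)/C(CO[Si](C)(C)C(C)(C)C)=C\c1cc(OC)c(OC)c(OC)c1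
A1 | alternative 1 | (Z)-trimethylsilyl enol ether of the open-chain aryl ketone with a methoxymethyl ether on the C2 oxygen and a pivalate on the C3 hydroxymethyl group | COCO[C@H](c1cc(OC)c(OC)c(OC)c1)[C@@H](/C=C(\O[Si](C)(C)C)c1cc(OC)c(OC)c(OC)c1)COC(=O)C(C)(C)C
A2 | alternative 1 | O-pivaloyl ester of the target | COc1cc(cc(OC)c1OC)C(=O)[C@H]2CO[C@H](c3cc(OC)c(OC)c(OC)c3)[C@@H]2COC(=O)C(C)(C)C
A3 | alternative 2 | methyl 2-diazo-3-[2-(3,4,5-trimethoxyphenyl)-1,3-dioxolan-2-yl]-4-[(3,4,5-trimethoxybenzyl)oxy]butanoate, C4 configured as in the target | COC(=O)C(=[N+]=[N-])[C@H](COCc1cc(OC)c(OC)c(OC)c1)C2(OCCO2)c3cc(OC)c(OC)c(OC)c3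
A4 | alternative 2 | methyl 2,3-cis-3,4-trans-2-(3,4,5-trimethoxyphenyl)-4-[2-(3,4,5-trimethoxyphenyl)-1,3-dioxolan-2-yl]oxolane-3-carboxylate | COc1cc(cc(OC)c1OC)C3(OCCO3)[C@H]2CO[C@H](c4cc(OC)c(OC)c(OC)c4)[C@@H]2C(=O)OC
A5 | alternative 3 | diethyl trans-2-(3,4,5-trimethoxyphenyl)-3-{[tert-butyl(dimethyl)silyl]oxymethyl}cyclopropane-1,1-dicarboxylate | CCOC(=O)C1(C(=O)OCC)[C@@H](c2cc(OC)c(OC)c(OC)c2)[C@@H]1CO[Si](C)(C)C(C)(C)C
A6 | alternative 3 | formaldehyde | C=O
A7 | alternative 3 | diethyl (4S,5S)-4-{[tert-butyl(dimethyl)silyl]oxymethyl}-5-(3,4,5-trimethoxyphenyl)oxolane-3,3-dicarboxylate | CCOC(=O)C1(C(=O)OCC)CO[C@H](c2cc(OC)c(OC)c(OC)c2)[C@@H]1CO[Si](C)(C)C(C)(C)C
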